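The south flask differed from its neighbour, the north-west flask, in the charge of free monomer, 0.50 M against 0.17 M, and both held 6.6 mM initiator for 5.0 h.

    free monomer + living end → monomer in chains + living end, rate k1*[living end]*[free monomer] (k1 = 0.055 M⁻¹ s⁻¹)
    monomer in chains + living end → free monomer + living end, rate k2*[living end] as long as [monomer in chains] is above zero (k2 = 0.0041 s⁻¹)
    free monomer + initiator → living end + monomer in chains (k3 = 0.0065 M⁻¹ s⁻¹)
    initiator → spent initiator (k4 = 3.6 × 10⁻⁴ s⁻¹)

- north-west: free monomer 0.17 M; initiator 6.6 mM; time 5.0 h
- south: free monomer 0.50 M; initiator 6.6 mM; time 5.0 h

- the average divides the monomer in chains by the number of chains begun, living and dead together
- run time (north-west): 5.0 h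

* which of the two ends with the longer chains by the average number of monomer units in a chain (chains begun, living or dead) ("neither" if they lie within 10%) (north-west / south / neither)
* average number of monomer units in a chain (chains begun, living or dead) at the end, north-west
* average number of monomer units in a chain (chains begun, living or dead) at the end, south

I began with the balance of the initiator, the reagent charged in the smaller amount. Each initiator can be captured by free monomer, which begins a chain, or it can decay to spent initiator. The capture rate grows with c(free monomer) and the decay rate does not, so the share that begins chains is c(free monomer) divided by the sum of c(free monomer) and the capture level. That capture level is the decay constant over the capture constant, the c(free monomer) at which both fates go equally fast, 0.0554 M; the ratio of c(free monomer) to it is the selectivity between the two fates. Taking the charged level gave a share of 75.4% in north-west and 90.0% in south.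

Next I turned to the chains. Growth and unzipping both scale with c(living end), so they balance at one level of free monomer, the ratio of their constants, 0.0745 M. I took what was charged above that floor to end in chains. Dividing by the chains begun gave 19.2 for north-west and 71.6 for south, so I expected south to end longer.

The weak link was the share, where I had used the charged level for a level that falls. In north-west I reckoned the initiator's half-life at the charge as 0.131 h, while free monomer, with living ends at my share of the initiator charge, closes on its floor with a half-life of 0.703 h, so I took the level to stay near the charge during most of the capture, and I kept the share. The run time covers 7.11 of those half-lives, so I expected north-west to come close to the floor.

The forecast gave south, with 19.6 for north-west, above mine, and 72 for south, noting that the “initiator is used up early”.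

The simulation gave 19.3 for north-west and 71.7 for south, so south ended longer. At 5.00 h, south held 0.00591 M of living end, with 0% of its initiator left. For the neighbour of south charged with 0.12 M of free monomer, the capture level gives a share of 68.4%, and the floor then gives a length of 10.1. That neighbour ended at 10.1.

(The constants used here were drawn at random within sensible limits; what happens was integrated by code.)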